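Take the closed, stirred vessel and decide how long the next run stays in it: the dawn time or the summer time.

common to all: starting material 0.50 M; reagent 1.25 M

| charge | time |
|---|---|
| summer | 50 h |
| dawn | 15 h |

    intermediate B ⇌ intermediate C (K1 = 0.50, k1 = 2.9 × 10⁻⁴ min⁻¹)
    starting material → intermediate A (k2 = 8.1 × 10⁻⁴ min⁻¹)
    starting material + reagent → intermediate B (k3 = 2.9 × 10⁻⁴ M⁻¹ min⁻¹)
    target → over-reaction product (k4 = 2.2 × 10⁻⁴ min⁻¹)
    intermediate A → target (k5 = 3.1 × 10⁻⁵ min⁻¹)

- which of these there is most of at the end, counted by the starting material in it, summer (intermediate B / intermediate C / starting material / intermediate A / target)
- which of these there is most of at the end, counted by the starting material in it, dawn (intermediate B / intermediate C / starting material / intermediate A / target)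
- amount of the one of these that there is most of at the end, in percent of the starting material charged, summer
- amount of the one of these that there is most of at the end, in percent of the starting material charged, dawn

Starting material leaves by two routes: alone to intermediate A, or with reagent to intermediate B. Reagent is charged in excess of starting material, so hold it at its charge, which makes both routes pseudo-first-order with a total loss constant λ of 0.00117 min⁻¹. The zero of the scale is the even split, a share of 0.5. At the charged reagent, the branching share φ, the constant of the lone step over λ, comes to 69.1%, more than the even split.

My reckoning multiplies φ by the fraction reacted. Dawn forms 45.0% of intermediate A and leaves 34.8% of starting material, less than intermediate A. Summer forms 67.0%. These figures are amounts formed, not amounts standing at the end: the step from intermediate A to target still takes some away, though its half-life of 16 d is longer than the summer time. Intermediate A leads at both times, and the starting material left at dawn is worth a further 24.0% of it, so leave the next run for the summer time.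

The forecast names intermediate A at 63.3% for summer and intermediate A at 44.5% for dawn. Its summer figure is lower than mine, on the ground of “Slow leakage to target”.

The simulation gives intermediate A at 63.5% for summer and intermediate A at 44.5% for dawn, where starting material stands at 35.3%. An earlier reading of the dawn flask puts another species ahead. Read the dawn flask at 4.0 h, with the same charges: φ times the fraction reacted gives 16.9% of intermediate A, with 75.5% of starting material left. That flask holds 16.9% of intermediate A, less than its 75.6% of starting material.

All constants are assumed, and the outcome is calculated.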